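**Plan**

Cyclopentane locants follow the name of the target: C1 (aryl, Me), C2 (H, Me), C3 (=CHBr), C4, C5.

1. Retrosynthesis: both C–Br bonds are cut last (aryl C–H and vinyl C–SiMe3 in the precursor). The ring bonds C1–C2 and C3–C4 are then cut together, leaving 5-methyl-2-(1-methylcyclopropyl)phenol (C1, C5, C4) and a 1-silylbuta-1,2-diene (C2, C3, exocyclic CH). The cyclopropane goes back to an isopropenylphenol and that to the acetophenone.
2. Forward: acetophenone → isopropenylphenol → methylcyclopropylphenol; the cyclopentane is the only ring built onto the arene that remains and arises in one cobalt-catalysed (3+2) step; both bromines enter in the final operation. No protecting group is used.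
3. Enabling feature: the phenolic oxygen sits on the aryl carbon next to the one bonded to C1, so O–C(aryl)=C(aryl)–C1 is a vinylogous carbinol. A cyclopropane on C1 is therefore a vinylogous cyclopropanol and can open to an ortho-quinone methide carrying a CH2–Co bond. The exocyclic C3=CH is the footprint of the central allene carbon, and SiMe3 marks the carbon that later carries Br.
4. Stereochemistry: C1 and C2 are both set in the C1–C2 bond formation inside a chiral bisphosphine–cobalt complex (absolute sense from the ligand, cis aryl/methyl from O–Co chelation). The (E) geometry comes from the allylcobalt and is passed to the bromide by retentive ipso-bromodesilylation.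

Key step: step 4

Assumption: the sense of induction of the chiral bisphosphine in step 4 has to be found by experiment, so the ligand antipode used is the one that gives the (1R,2R) product.

Step 1
Reactants: 1 1-(2-hydroxy-4-methylphenyl)ethan-1-one
Product: 2 5-methyl-2-(prop-1-en-2-yl)phenol
Conditions: Ph3PCH3Br (2.5 equiv), KOtBu (2.5 equiv), THF, 0 °C to reflux
Reagents that add atoms: methyltriphenylphosphonium bromide, C[P+](c1ccccc1)(c1ccccc1)c1ccccc1.[Br-]
Why: Wittig methylenation, in which the first equivalent of ylide only deprotonates the phenol and the excess should convert the ketone of the phenoxide into the 1,1-disubstituted alkene on heating; no stereocentre is formed.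

Step 2
Reactants: 2 5-methyl-2-(prop-1-en-2-yl)phenol
Product: 3 5-methyl-2-(1-methylcyclopropyl)phenol
Conditions: Et2Zn (2.5 equiv), CH2I2 (3.0 equiv), CH2Cl2, 0 °C to rt
Reagents that add atoms: diiodomethane, ICI
Why: Simmons–Smith cyclopropanation with the Et2Zn/CH2I2 carbenoid, which the zinc phenoxide formed in the flask should hold next to the electron-rich 1,1-disubstituted alkene; the product is achiral.

Step 3
Reactants: 4 4-(trimethylsilyl)but-3-yn-2-ol (racemic)
Product: 7 (buta-1,2-dien-1-yl)trimethylsilane (racemic), via sulfonylhydrazine adduct 5 (not isolated), via propargylic diazene 6 (not isolated)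
Conditions: 2-nitrobenzenesulfonohydrazide (1.3 equiv), PPh3 (1.3 equiv), DEAD (1.3 equiv), THF, −15 °C to 23 °C
Reagents that add atoms: none
Why: Mitsunobu N-alkylation of the sulfonylhydrazide by the propargylic alcohol, loss of the sulfinic acid on warming and retro-ene loss of N2 from the propargylic diazene should give the silylallene in one flask, racemic because 4 is racemic.

Step 4
Reactants: 3 5-methyl-2-(1-methylcyclopropyl)phenol; 7 (buta-1,2-dien-1-yl)trimethylsilane (racemic, 1.5 equiv)
Product: 10 5-methyl-2-[(1R,2R,3E)-1,2-dimethyl-3-[(trimethylsilyl)methylidene]cyclopentyl]phenol, via quinone methide alkylcobalt 8 (not isolated), via allylcobalt 9 (not isolated)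
Conditions: CoBr2 (10 mol %), QuinoxP* (12 mol %) of the handedness that delivers (1R,2R)-10, Zn (20 mol %), DABCO (50 mol %), MeCN, 60 °C
Reagents that add atoms: none
Why: Proposed new method: the monovalent cobalt phenoxide of 3 should cleave one of the two equivalent C1–CH2 bonds of the cyclopropane by a six-membered shift of cobalt from oxygen to that CH2 through the ortho aryl carbon (the vinylogous form of the β-carbon elimination of cobalt cyclopropoxides; the loss of aromaticity is estimated to be roughly offset by the released ring strain), giving the quinone methide alkylcobalt 8, whose Co–CH2 bond should add to the central carbon of allene 7 to form C3–C4 and the allylcobalt 9. Intramolecular 1,4-allylation of the quinone methide through the methyl-bearing allyl terminus then forms C1–C2, restores the phenol and returns cobalt to oxygen, so that the O–H of the next molecule of 3 turns the catalyst over; the closest known reaction type is the cobalt–diphosphine formal (3+2) annulation of cyclopropanols with allenes (homoenolate formation, allene insertion, carbonyl allylation). The cyclopentane closes in a 5-exo-trig mode on the exocyclic C=C of the quinone methide. C1 and C2 are created together in that closure: their absolute configuration should be controlled by the chiral bisphosphine on cobalt, which acts on an allylcobalt that equilibrates by π–σ–π shifts and so uses both enantiomers of racemic 7, and the cis relation of aryl and C2 methyl by the O–Co chelated, closed transition structure. The step needs bond formation at the CHMe terminus and not at the CHSi terminus, which cobalt sitting α to silicon and the bulk of SiMe3 should secure, and one alkene geometry, for which the syn position of silicon on the 2-substituted allyl should give the (E)-vinylsilane.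

Step 5
Reactants: 10 5-methyl-2-[(1R,2R,3E)-1,2-dimethyl-3-[(trimethylsilyl)methylidene]cyclopentyl]phenol
Product: 12 4-bromo-2-[(1R,2R,3E)-3-(bromomethylidene)-1,2-dimethylcyclopentyl]-5-methylphenol, via ring-brominated vinylsilane 11 (not isolated)
Conditions: NBS (2.1 equiv), MeCN, −20 °C to rt
Reagents that add atoms: N-bromosuccinimide, O=C1CCC(=O)N1Br
Why: Electrophilic aromatic bromination para to the hydroxyl group (as in thymol) by the first equivalent and ipso-bromodesilylation of the vinylsilane by the second, which should pass through the tertiary β-silyl cation and so replace silicon by bromine with retention of the (E) geometry.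

**Compound list**

1 | 1-(2-hydroxy-4-methylphenyl)ethan-1-one | CC(=O)c1ccc(C)cc1O | starting material
2 | 5-methyl-2-(prop-1-en-2-yl)phenol | CC(=C)c1ccc(C)cc1O | intermediate
3 | 5-methyl-2-(1-methylcyclopropyl)phenol | Cc1ccc(C2(C)CC2)c(O)c1 | intermediate
4 | 4-(trimethylsilyl)but-3-yn-2-ol (racemic) | CC(O)C#C[Si](C)(C)C | starting material
5 | N-[4-(trimethylsilyl)but-3-yn-2-yl]-2-nitrobenzenesulfonohydrazide (racemic) | CC(C#C[Si](C)(C)C)N(N)S(=O)(=O)c1ccccc1[N+](=O)[O-] | intermediate
6 | [4-(trimethylsilyl)but-3-yn-2-yl]diazene (racemic) | CC(N=N)C#C[Si](C)(C)C | intermediate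
7 | (buta-1,2-dien-1-yl)trimethylsilane (racemic) | CC=C=C[Si](C)(C)C | intermediate
8 | ortho-quinone methide alkylcobalt species (ligands on cobalt not shown) | CC(CC[Co])=C1C=CC(C)=CC1=O | intermediate
9 | silyl-substituted allylcobalt species (ligands on cobalt not shown, alkene geometry not fixed) | CC=C(CCC(C)=C1C=CC(C)=CC1=O)C([Co])[Si](C)(C)C | intermediate
10 | 5-methyl-2-[(1R,2R,3E)-1,2-dimethyl-3-[(trimethylsilyl)methylidene]cyclopentyl]phenol | Cc1ccc([C@]2(C)CC/C(=C\[Si](C)(C)C)[C@@H]2C)c(O)c1 | intermediate
11 | 4-bromo-2-[(1R,2R,3E)-1,2-dimethyl-3-[(trimethylsilyl)methylidene]cyclopentyl]-5-methylphenol | Cc1cc(O)c([C@]2(C)CC/C(=C\[Si](C)(C)C)[C@@H]2C)cc1Br | intermediate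
12 | 4-bromo-2-[(1R,2R,3E)-3-(bromomethylidene)-1,2-dimethylcyclopentyl]-5-methylphenol | Cc1cc(O)c([C@]2(C)CC/C(=C\Br)[C@@H]2C)cc1Br | target

**Count and risks**

Total step count: 5. Longest linear sequence: 4 steps (steps 1, 2, 4, 5); step 3 supplies the allene.

Step 4 (proposed new method). The cyclopropane may fail to open at the phenoxide, the alkylcobalt may undergo β-hydride elimination and end in chromene-type products, bond formation may occur at the silyl-bearing allyl terminus, or the facial selectivity of the 1,4-allylation may be poor (trans isomer, low enantiomeric purity). The fallback uses known chemistry and runs from 1 back to 10. Silylation of 1 (TIPSOTf, 2,6-lutidine) gives 1-[4-methyl-2-(triisopropylsilyloxy)phenyl]ethan-1-one F1, and TMSOTf/Et3N gives the trimethylsilyl enol ether F2. Simmons–Smith cyclopropanation (Et2Zn, CH2I2) gives the siloxycyclopropane F3, and K2CO3/MeOH frees the 1-arylcyclopropan-1-ol F4. The known cobalt–diphosphine (3+2) annulation of this true cyclopropanol with 7 (CoBr2, QuinoxP* of the appropriate hand, Zn, DABCO, MeCN) forms the same two ring bonds in one operation and gives the tertiary benzylic cyclopentanol F5; the ligand has to set C2 here. Me2TiCl2 (from Me2Zn and TiCl4, CH2Cl2, −30 °C) then replaces the hydroxyl by methyl through the benzylic cation, with methyl expected to enter trans to the C2 methyl, to give the silyl ether F6. TBAF returns to 10. In this fallback the quaternary centre is set by substrate control and no longer depends on the allylation transition structure.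

Step 5. The ring may be brominated a second time, the alkene geometry may be lost during the ipso-substitution, or the free phenol oxygen may capture the β-silyl cation. The fallback runs from 10 back to 12 and separates the two halogenations. Ac2O/pyridine gives the aryl acetate F7, which deactivates the ring and masks the oxygen. NBS in MeCN then performs only the ipso-bromodesilylation to give the vinyl bromide acetate F8. K2CO3/MeOH frees the phenol F9, and one equivalent of NBS at −20 °C brominates para to the hydroxyl to give 12.

Step 2. Zinc halide may promote dimerisation or cyclisation of the isopropenylphenol, and the carbenoid may alkylate the oxygen. The fallback runs from 2 back to 3 by dihalocarbene addition and reduction on the masked phenol. TIPSOTf/2,6-lutidine gives the silyl ether F10. Dibromocarbene (CHBr3, KOtBu, pentane, 0 °C) gives the gem-dibromocyclopropane F11. Bu3SnH/AIBN removes both bromines to give the silyl-protected methylcyclopropane F12, and TBAF returns to 3.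

Further compounds
F1 | step 4 | 1-[4-methyl-2-(triisopropylsilyloxy)phenyl]ethan-1-one | CC(=O)c1ccc(C)cc1O[Si](C(C)C)(C(C)C)C(C)C
F2 | step 4 | triisopropyl{5-methyl-2-[1-(trimethylsilyloxy)ethenyl]phenoxy}silane | C=C(O[Si](C)(C)C)c1ccc(C)cc1O[Si](C(C)C)(C(C)C)C(C)C
F3 | step 4 | triisopropyl{5-methyl-2-[1-(trimethylsilyloxy)cyclopropyl]phenoxy}silane | Cc1ccc(C2(O[Si](C)(C)C)CC2)c(O[Si](C(C)C)(C(C)C)C(C)C)c1
F4 | step 4 | 1-[4-methyl-2-(triisopropylsilyloxy)phenyl]cyclopropan-1-ol | Cc1ccc(C2(O)CC2)c(O[Si](C(C)C)(C(C)C)C(C)C)c1
F5 | step 4 | 2-methyl-1-[4-methyl-2-(triisopropylsilyloxy)phenyl]-3-[(E)-(trimethylsilyl)methylidene]cyclopentan-1-ol (C2 as in 10, either carbinol epimer) | Cc1ccc(C2(O)CC/C(=C\[Si](C)(C)C)[C@@H]2C)c(O[Si](C(C)C)(C(C)C)C(C)C)c1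
F6 | step 4 | triisopropyl{5-methyl-2-[(1R,2R,3E)-1,2-dimethyl-3-[(trimethylsilyl)methylidene]cyclopentyl]phenoxy}silane | Cc1ccc([C@]2(C)CC/C(=C\[Si](C)(C)C)[C@@H]2C)c(O[Si](C(C)C)(C(C)C)C(C)C)c1
F7 | step 5 | 5-methyl-2-[(1R,2R,3E)-1,2-dimethyl-3-[(trimethylsilyl)methylidene]cyclopentyl]phenyl acetate | CC(=O)Oc1cc(C)ccc1[C@]2(C)CC/C(=C\[Si](C)(C)C)[C@@H]2C
F8 | step 5 | 2-[(1R,2R,3E)-3-(bromomethylidene)-1,2-dimethylcyclopentyl]-5-methylphenyl acetate | CC(=O)Oc1cc(C)ccc1[C@]2(C)CC/C(=C\Br)[C@@H]2C
F9 | step 5 | 2-[(1R,2R,3E)-3-(bromomethylidene)-1,2-dimethylcyclopentyl]-5-methylphenol | Cc1ccc([C@]2(C)CC/C(=C\Br)[C@@H]2C)c(O)c1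
F10 | step 2 | triisopropyl[5-methyl-2-(prop-1-en-2-yl)phenoxy]silane | CC(=C)c1ccc(C)cc1O[Si](C(C)C)(C(C)C)C(C)C
F11 | step 2 | [2-(2,2-dibromo-1-methylcyclopropyl)-5-methylphenoxy]triisopropylsilane (racemic) | Cc1ccc(C2(C)CC2(Br)Br)c(O[Si](C(C)C)(C(C)C)C(C)C)c1
F12 | step 2 | triisopropyl[5-methyl-2-(1-methylcyclopropyl)phenoxy]silane | Cc1ccc(C2(C)CC2)c(O[Si](C(C)C)(C(C)C)C(C)C)c1
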